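**Remark:** acid 2 and hydroxytyrosol acetate 17 are taken as purchasable. Pyran locants used throughout: O1, C2 (methyl), C3 (hydroxymethyl), C4 (acetate arm), C5 (CO2Me), C6.

## Retrosynthetic overview

1. 21 ⇒ 20 (global desilylation) ⇒ 16 + 18: the C4–CH2 bond is made last by conjugate addition–elimination (SN2′) of the lithium enolate of silylated hydroxytyrosol acetate, which sets C4 anti to the C2 methyl and C3 silyloxymethyl groups.
2. 16 ⇒ 14: the C4 carbonyl of a 4-pyranone is a temporary oxidation level; 1,2-reduction and Ferrier-type transposition with MeOH move the leaving group to C6 and make C4 electrophilic.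
3. 14 ⇒ 11: the dihydropyran (O1, C2, C3, C4, C5, C6) is not assembled as a six-ring but grown from the four-membered oxetan-2-one ring (O1, C2, C3, C4) of a cis-β-lactone by inserting C5 and C6 into its acyl C4–O1 bond.
4. Enabling feature: in the pyran, O1–C2–C3–C4 is a β-oxygenated (aldol) array and O1–C6H=C5(CO2Me) is a vinylogous carbonate, i.e. a masked formylacetate. C4 can therefore act as a strained acyl donor towards an acetate enolate (C5), and O1 can recapture a formyl carbon (C6).
5. 11 ⇒ 9 ⇒ Evans syn-aldol of acetaldehyde with a 3-silyloxypropanoyl imide (sets C2 and C3). Ring order: oxetan-2-one (step 4), then dihydropyran (step 5); the arene is bought.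

Key step: step 5

## Route

Step 1
Reactants: 1 (R)-4-benzyl-1,3-oxazolidin-2-one; 2 3-[(tert-butyldiphenylsilyl)oxy]propanoic acid
Product: 4 (R)-4-benzyl-3-{3-[(tert-butyldiphenylsilyl)oxy]propanoyl}-1,3-oxazolidin-2-one, via mixed pivalic anhydride 3 (not isolated)
Conditions: t-BuCOCl, Et3N, THF, −20 °C; then 1, LiCl, −20 °C to rt
Reagents that add atoms: none
Why: Mixed-anhydride N-acylation of an Evans oxazolidinone (LiCl/Et3N variant) needs no strong base and leaves the silyl ether and the auxiliary stereocenter untouched.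

Step 2
Reactants: 4 (R)-4-benzyl-3-{3-[(tert-butyldiphenylsilyl)oxy]propanoyl}-1,3-oxazolidin-2-one; 5 acetaldehyde
Product: 7 (R)-4-benzyl-3-[(2R,3S)-2-{[(tert-butyldiphenylsilyl)oxy]methyl}-3-hydroxybutanoyl]-1,3-oxazolidin-2-one, via Z boron enolate 6 (not isolated)
Conditions: n-Bu2BOTf, i-Pr2NEt, CH2Cl2, 0 °C; then 5, −78 to 0 °C; pH 7 buffer, MeOH, H2O2
Reagents that add atoms: none
Why: Evans boron aldol reaction, in which the Z enolate reacts through a Zimmerman–Traxler chair on the face opposite the benzyl group, so the (R)-auxiliary should give the syn adduct carrying the future C2 (carbinol carbon, S) and C3 (α-carbon) of the target.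

Step 3
Reactants: 7 (R)-4-benzyl-3-[(2R,3S)-2-{[(tert-butyldiphenylsilyl)oxy]methyl}-3-hydroxybutanoyl]-1,3-oxazolidin-2-one
Product: 9 (2R,3S)-2-{[(tert-butyldiphenylsilyl)oxy]methyl}-3-hydroxybutanoic acid, via lithium peroxycarboxylate 8 (not isolated)
Conditions: LiOH, H2O2, THF/H2O, 0 °C; then Na2SO3; 1 M HCl to pH 3
Reagents that add atoms: hydrogen peroxide (as LiOOH), OO
Why: Hydroperoxide-mediated exocyclic cleavage of the imide (LiOOH) should free the acid at 0 °C without retro-aldol or epimerization and return the auxiliary.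

Step 4
Reactants: 9 (2R,3S)-2-{[(tert-butyldiphenylsilyl)oxy]methyl}-3-hydroxybutanoic acid
Product: 11 (3R,4S)-3-{[(tert-butyldiphenylsilyl)oxy]methyl}-4-methyloxetan-2-one (cis), via mixed sulfonic anhydride 10 (not isolated)
Conditions: PhSO2Cl, pyridine, 0 to 4 °C
Reagents that add atoms: none
Why: β-Lactonization by carboxyl activation (4-exo-trig acyl substitution by the hydroxyl) breaks no bond at either stereocenter, so the syn acid should give the cis lactone.

Step 5
Reactants: 11 (3R,4S)-3-{[(tert-butyldiphenylsilyl)oxy]methyl}-4-methyloxetan-2-one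
Product: 14 methyl (2S,3R)-3-{[(tert-butyldiphenylsilyl)oxy]methyl}-2-methyl-4-oxo-3,4-dihydro-2H-pyran-5-carboxylate, via hydroxy keto ester 12 (not isolated), via enaminone 13 (not isolated)
Conditions: LiN(i-Pr)2, MeOAc (3 equiv), THF, −78 °C; then 11, −78 to −40 °C; AcOH; concentrate; Me2NCH(OMe)2, CH2Cl2, rt; then BF3·OEt2, rt
Reagents that add atoms: methyl acetate, COC(C)=O; N,N-dimethylformamide dimethyl acetal, COC(OC)N(C)C
Why: Two-atom ring expansion by acyl C4–O1 cleavage and reclosure (Claisen-type acylation of an ester enolate by a β-lactone, then a Maitland–Japp-type dihydropyranone annulation): the enolate attacks the strained lactone carbonyl C4, the ring opens to the C2 alkoxide, and the β-ketoester is at once deprotonated at C5, which protects the new ketone from enolizing towards C3. After the acidic quench the doubly activated C5 methylene condenses with Me2NCH(OMe)2 to the enaminone (C5=C6), and BF3·OEt2 triggers attack of the C2 hydroxyl on C6 with loss of dimethylamine. The pyran closes by 6-endo-trig conjugate addition–elimination (vinylogous transamidation), the only mode open to a hydroxyl placed 1,5 to C6; the closest known reactions are the ring opening of β-lactones by ester enolates and the formation of 5-alkoxycarbonyl-2,3-dihydro-4-pyranones from δ-hydroxy-β-ketoesters and formamide acetals. No stereocenter is made: C2 and C3 are carried over from 11, because the C2–O bond is never broken and C3 stays sp3. The step needs acyl–oxygen rather than alkyl–oxygen cleavage (hard lithium enolate, ring strain), reaction of the formamide acetal at C5 only (the sole acidic CH2), and ring closure onto C6 rather than lactonization onto the methyl ester (low temperature, enolate form of the ketoester before the quench).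

Step 6
Reactants: 14 methyl (2S,3R)-3-{[(tert-butyldiphenylsilyl)oxy]methyl}-2-methyl-4-oxo-3,4-dihydro-2H-pyran-5-carboxylate
Product: 16 methyl (2S,3R,6RS)-3-{[(tert-butyldiphenylsilyl)oxy]methyl}-6-methoxy-2-methyl-3,6-dihydro-2H-pyran-5-carboxylate, via allylic alcohol 15 (not isolated)
Conditions: NaBH4, CeCl3·7H2O, MeOH, −78 °C; then pyridinium p-toluenesulfonate (cat.), MeOH, 0 °C to rt
Reagents that add atoms: methanol, CO
Why: Luche 1,2-reduction of the vinylogous-ester ketone followed by acid-catalysed Ferrier-type allylic transposition (as in a Stork–Danheiser sequence) should capture the vinylogous oxocarbenium ion with methanol at C6 and turn C4 into the β-carbon of an enoate; the C6 epimers are both usable because C6 becomes sp2 again in step 8.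

Step 7
Reactants: 17 2-(3,4-dihydroxyphenyl)ethyl acetate
Product: 18 2-[3,4-bis(tert-butyldimethylsilyloxy)phenyl]ethyl acetate
Conditions: t-BuMe2SiCl, imidazole, DMF, rt
Reagents that add atoms: tert-butyldimethylsilyl chloride, CC(C)(C)[Si](C)(C)Cl
Why: Imidazole-promoted silylation masks both acidic phenols before enolate formation and does not touch the acetate.

Step 8
Reactants: 16 methyl (2S,3R,6RS)-3-{[(tert-butyldiphenylsilyl)oxy]methyl}-6-methoxy-2-methyl-3,6-dihydro-2H-pyran-5-carboxylate; 18 2-[3,4-bis(tert-butyldimethylsilyloxy)phenyl]ethyl acetate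
Product: 20 methyl (2S,3R,4S)-4-(2-{2-[3,4-bis(tert-butyldimethylsilyloxy)phenyl]ethoxy}-2-oxoethyl)-3-{[(tert-butyldiphenylsilyl)oxy]methyl}-2-methyl-3,4-dihydro-2H-pyran-5-carboxylate, via lithium enolate 19 (not isolated)
Conditions: LiN(i-Pr)2, 18, THF, −78 °C; then 16, DMPU, −78 to −20 °C; NH4Cl (aq)
Reagents that add atoms: none
Why: Conjugate addition–elimination (SN2′: Michael addition, then E1cB loss of methoxide) of the ester enolate to the cyclic β′-alkoxy enoate should add the nucleophile to C4 anti to the C3 silyloxymethyl and C2 methyl groups, which share one face, setting C4 (3,4-trans), while loss of methoxide from C6 restores the O1–C6=C5 vinylogous carbonate.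

Step 9
Reactants: 20 methyl (2S,3R,4S)-4-(2-{2-[3,4-bis(tert-butyldimethylsilyloxy)phenyl]ethoxy}-2-oxoethyl)-3-{[(tert-butyldiphenylsilyl)oxy]methyl}-2-methyl-3,4-dihydro-2H-pyran-5-carboxylate
Product: 21 methyl (2S,3R,4S)-4-{2-[2-(3,4-dihydroxyphenyl)ethoxy]-2-oxoethyl}-3-(hydroxymethyl)-2-methyl-3,4-dihydro-2H-pyran-5-carboxylate (CNP0204147.2)
Conditions: HF·pyridine, pyridine, THF, 0 °C to rt
Reagents that add atoms: none
Why: Global fluoride desilylation under buffered acidic conditions should remove all three silyl groups without generating the alkoxide that could lactonize the freed C3 hydroxymethyl onto the neighbouring ester or cleave the phenethyl ester.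

## Compound list

1 | (R)-4-benzyl-1,3-oxazolidin-2-one | O=C1OC[C@@H](Cc2ccccc2)N1 | starting material
2 | 3-[(tert-butyldiphenylsilyl)oxy]propanoic acid | OC(=O)CCO[Si](c1ccccc1)(c1ccccc1)C(C)(C)C | starting material
3 | mixed anhydride of 2 with pivalic acid (formed in the flask) | CC(C)(C)C(=O)OC(=O)CCO[Si](c1ccccc1)(c1ccccc1)C(C)(C)C | intermediate
4 | (R)-4-benzyl-3-{3-[(tert-butyldiphenylsilyl)oxy]propanoyl}-1,3-oxazolidin-2-one | O=C1OC[C@@H](Cc2ccccc2)N1C(=O)CCO[Si](c1ccccc1)(c1ccccc1)C(C)(C)C | intermediate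
5 | acetaldehyde | CC=O | starting material
6 | Z di-n-butylboron enolate of 4 (formed in the flask) | O=C1OC[C@@H](Cc2ccccc2)N1/C(OB(CCCC)CCCC)=C/CO[Si](c1ccccc1)(c1ccccc1)C(C)(C)C | intermediate
7 | (R)-4-benzyl-3-[(2R,3S)-2-{[(tert-butyldiphenylsilyl)oxy]methyl}-3-hydroxybutanoyl]-1,3-oxazolidin-2-one | O=C1OC[C@@H](Cc2ccccc2)N1C(=O)[C@H](CO[Si](c1ccccc1)(c1ccccc1)C(C)(C)C)[C@H](C)O | intermediate
8 | lithium (2R,3S)-2-{[(tert-butyldiphenylsilyl)oxy]methyl}-3-hydroxybutaneperoxoate (formed in the flask) | [Li+].[O-]OC(=O)[C@H](CO[Si](c1ccccc1)(c1ccccc1)C(C)(C)C)[C@H](C)O | intermediate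
9 | (2R,3S)-2-{[(tert-butyldiphenylsilyl)oxy]methyl}-3-hydroxybutanoic acid | OC(=O)[C@H](CO[Si](c1ccccc1)(c1ccccc1)C(C)(C)C)[C@H](C)O | intermediate
10 | mixed anhydride of 9 with benzenesulfonic acid (formed in the flask) | O=S(=O)(OC(=O)[C@H](CO[Si](c1ccccc1)(c1ccccc1)C(C)(C)C)[C@H](C)O)c1ccccc1 | intermediate
11 | (3R,4S)-3-{[(tert-butyldiphenylsilyl)oxy]methyl}-4-methyloxetan-2-one (cis-β-lactone) | O1[C@@H](C)[C@@H](CO[Si](c2ccccc2)(c2ccccc2)C(C)(C)C)C1=O | intermediate
12 | methyl (4R,5S)-4-{[(tert-butyldiphenylsilyl)oxy]methyl}-5-hydroxy-3-oxohexanoate (formed in the flask) | COC(=O)CC(=O)[C@H](CO[Si](c1ccccc1)(c1ccccc1)C(C)(C)C)[C@H](C)O | intermediate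
13 | methyl (4R,5S)-4-{[(tert-butyldiphenylsilyl)oxy]methyl}-2-[(dimethylamino)methylidene]-5-hydroxy-3-oxohexanoate (formed in the flask) | COC(=O)C(=CN(C)C)C(=O)[C@H](CO[Si](c1ccccc1)(c1ccccc1)C(C)(C)C)[C@H](C)O | intermediate
14 | methyl (2S,3R)-3-{[(tert-butyldiphenylsilyl)oxy]methyl}-2-methyl-4-oxo-3,4-dihydro-2H-pyran-5-carboxylate | COC(=O)C1=CO[C@@H](C)[C@@H](CO[Si](c2ccccc2)(c2ccccc2)C(C)(C)C)C1=O | intermediate
15 | methyl (2S,3S,4RS)-3-{[(tert-butyldiphenylsilyl)oxy]methyl}-4-hydroxy-2-methyl-3,4-dihydro-2H-pyran-5-carboxylate (formed in the flask; C2/C3 as in 14) | COC(=O)C1=CO[C@@H](C)[C@@H](CO[Si](c2ccccc2)(c2ccccc2)C(C)(C)C)C1O | intermediate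
16 | methyl (2S,3R,6RS)-3-{[(tert-butyldiphenylsilyl)oxy]methyl}-6-methoxy-2-methyl-3,6-dihydro-2H-pyran-5-carboxylate | COC1O[C@@H](C)[C@@H](CO[Si](c2ccccc2)(c2ccccc2)C(C)(C)C)C=C1C(=O)OC | intermediate
17 | 2-(3,4-dihydroxyphenyl)ethyl acetate (hydroxytyrosol acetate) | CC(=O)OCCc1ccc(O)c(O)c1 | starting material
18 | 2-[3,4-bis(tert-butyldimethylsilyloxy)phenyl]ethyl acetate | CC(=O)OCCc1ccc(O[Si](C)(C)C(C)(C)C)c(O[Si](C)(C)C(C)(C)C)c1 | intermediate
19 | lithium enolate of 18 (formed in the flask) | [Li+].[O-]C(=C)OCCc1ccc(O[Si](C)(C)C(C)(C)C)c(O[Si](C)(C)C(C)(C)C)c1 | intermediate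
20 | methyl (2S,3R,4S)-4-(2-{2-[3,4-bis(tert-butyldimethylsilyloxy)phenyl]ethoxy}-2-oxoethyl)-3-{[(tert-butyldiphenylsilyl)oxy]methyl}-2-methyl-3,4-dihydro-2H-pyran-5-carboxylate | COC(=O)C1=CO[C@@H](C)[C@@H](CO[Si](c2ccccc2)(c2ccccc2)C(C)(C)C)[C@@H]1CC(=O)OCCc1ccc(O[Si](C)(C)C(C)(C)C)c(O[Si](C)(C)C(C)(C)C)c1 | intermediate
21 | methyl (2S,3R,4S)-4-{2-[2-(3,4-dihydroxyphenyl)ethoxy]-2-oxoethyl}-3-(hydroxymethyl)-2-methyl-3,4-dihydro-2H-pyran-5-carboxylate | COC(=O)C1=CO[C@@H](C)[C@@H](CO)[C@@H]1CC(=O)OCCc1ccc(O)c(O)c1 | target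

## Step count and risks

Total step count: 9. Longest linear sequence: 8 steps (steps 1–6, 8, 9).

Steps most likely to fail:

1. **Step 8.** The basic lithium enolate may self-condense (Claisen) or remove the allylic C3 proton of 16 instead of adding to the hindered α-branched enoate, and face selectivity at C4 could erode. The fallback sets out from 16 (with 18) and comes back at 20. Meldrum's acid with catalytic Et3N in MeCN, a soft and weakly basic carbon acid, should add to C4 of 16 and expel methanol to give the Meldrum's acid adduct F1. In parallel, 18 is reduced with i-Bu2AlH (CH2Cl2, −78 °C) to 2-[3,4-bis(tert-butyldimethylsilyloxy)phenyl]ethanol F2. Heating F1 with F2 in toluene at 100 °C should open the dioxanedione, lose acetone and CO2, and give 20 (the known alcoholysis–decarboxylation of monosubstituted Meldrum's acids).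

2. **Step 5.** The enolate may deprotonate the lactone at C3 (β-elimination or epimerization), the lithium alkoxide of the opened product may undergo retro-aldol cleavage or lactonize onto the methyl ester, and C3 may epimerize or the ring may open by retro-oxa-Michael reaction during the basic aminomethylenation. The fallback sets out from 11 and comes back at 14. Me2AlCl-mediated aminolysis of 11 with MeNH(OMe)·HCl under non-basic conditions gives the β-hydroxy Weinreb amide F3. Its chelated tetrahedral adduct with the lithium enolate of methyl acetate persists until the acidic quench, so 12 is released only on work-up and can be isolated and purified. Compound 12 is then cyclocondensed with Me2NCH(OMe)2 and BF3·OEt2 to 14.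

3. **Step 6.** Hydride may add in conjugate fashion at C6, and the acid-promoted ionization may end in proton loss from C3 (forming a 2H-pyran and erasing the C3 stereocenter) or stop at the 4-methoxy isomer. The fallback sets out from 14 and comes back at 16. Compound 15 is isolated after the Luche reduction and acetylated (Ac2O, pyridine, DMAP) to the allylic acetate F4. F4 then undergoes palladium-catalysed allylic substitution with methanol (Pd(OAc)2, 2-(di-tert-butylphosphino)biphenyl, Et2Zn, MeOH, THF, rt; Tsuji–Trost etherification through zerovalent palladium formed in the flask). The zinc methoxide should attack the oxygen-bearing allyl terminus C6, as in palladium-catalysed O-glycosylation of glycal 3-acetates, giving 16 without a free cation.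

Further compounds
F1 | step 8 | methyl (2S,3R,4R)-3-{[(tert-butyldiphenylsilyl)oxy]methyl}-4-(2,2-dimethyl-4,6-dioxo-1,3-dioxan-5-yl)-2-methyl-3,4-dihydro-2H-pyran-5-carboxylate | COC(=O)C1=CO[C@@H](C)[C@@H](CO[Si](c2ccccc2)(c2ccccc2)C(C)(C)C)[C@@H]1C1C(=O)OC(C)(C)OC1=O
F2 | step 8 | 2-[3,4-bis(tert-butyldimethylsilyloxy)phenyl]ethanol | OCCc1ccc(O[Si](C)(C)C(C)(C)C)c(O[Si](C)(C)C(C)(C)C)c1
F3 | step 5 | (2R,3S)-2-{[(tert-butyldiphenylsilyl)oxy]methyl}-3-hydroxy-N-methoxy-N-methylbutanamide | CON(C)C(=O)[C@H](CO[Si](c1ccccc1)(c1ccccc1)C(C)(C)C)[C@H](C)O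
F4 | step 6 | methyl (2S,3R,4RS)-4-acetoxy-3-{[(tert-butyldiphenylsilyl)oxy]methyl}-2-methyl-3,4-dihydro-2H-pyran-5-carboxylate | COC(=O)C1=CO[C@@H](C)[C@@H](CO[Si](c2ccccc2)(c2ccccc2)C(C)(C)C)C1OC(C)=O
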